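## Structural features

The target is a 2,3-dihydro-1-benzofuran: a benzene ring fused through C3a and C7a to a five-membered ring whose other members are O1, C2 and C3. C2 carries a 3-oxoprop-1-en-2-yl group (a 2-substituted acrolein), C3 carries a 3-methylbutanoyloxy group, and C5, para to O1, carries a 1-(acyloxy)ethyl chain acylated by (2R)-2-methylbutanoic acid. Of the four stereocentres, C2 (R) and C3 (S) are neighbours and trans on the five-membered ring, whereas the side-chain carbinol carbon (R) and the α-carbon of its acyl group (R) are isolated and must be set independently. The fragile groups are the enal (a polymerisable Michael acceptor), the two benzylic esters (C3 is ortho-related and the side-chain carbinol para-related to O1, so both ionise easily once the aryl ether exists, and loss of the C3 acyloxy group with H2 would aromatise the ring to a benzofuran), and the base-epimerisable α-stereocentre of the 2-methylbutanoate. The real difficulty is the contiguous oxygenated array C3–C2–Cα–CHO in one absolute configuration, with three differently functionalised oxygens, which calls for orthogonal handling of four hydroxyl groups and a late release of the aldehyde. The key step exploits the fact that O1 joins the sp3 carbon C2 to the arene carbon C7a: the heterocycle can be closed by aryl C–O bond formation from an ortho-bromoarene. Once it is opened, C3, C2, the acrolein α-carbon and the formyl carbon with their three oxygens are the aldol adduct of an aryl aldehyde and a dihydroxyacetone unit. Because this closure breaks no bond at C2 or C3, an anti diol maps directly onto the trans ring.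

## Logic of the disconnections

16 to 15. The formyl C=O is taken back to a primary allylic C–OH; no skeletal bond is cut. The enal is the most reactive group and should exist only in the last compound. The demand is an oxidant that is neutral and stops at the aldehyde, because both benzylic esters of 15 ionise in acid.

15 to 14. The O–H bond of the allylic alcohol is exchanged for an O–Si bond. The primary oxygen has to be masked during ring closure and C3 acylation. The demand is a desilylation that neither moves nor removes the C3 ester.

14 to 13. The acyl C–O bond of the C3 ester is cut, leaving the free C3 alcohol and an activated acyl donor. Acylating after the ring closure keeps a migration-prone ester out of the basic coupling. The demand is that 13 has exactly one free hydroxyl and that acylation proceeds with retention under non-ionising conditions.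

13 to 12. The aryl ether bond C7a–O1 is cut, opening the five-membered ring to an ortho-bromoarene bearing an anti 1,2-diol. Ring stereochemistry becomes acyclic diol stereochemistry and the heterocycle disappears. The demand is a C–O coupling that selects the C2 hydroxyl over the C3 hydroxyl and tolerates an ester and a silyl ether in hot carbonate.

12 to 11. The O–Si bond on the primary oxygen is cut, giving the triol. The demand is silylation of the primary hydroxyl only, in the presence of two secondary ones.

11 to 10. The three O–H bonds are traced back to one ketal (two C–O bonds) and one silyl ether. The masked form is what the preceding carbonyl and organometallic steps need. The demand is a single acid treatment that removes both groups without ionising a benzylic C–O bond; this is easier here, while the arene still carries bromine and not the ring oxygen.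

10 to 8 and 9. The acyl C–O bond of the side-chain ester is cut. The chiral acid 9 enters after every ylide and Grignard step, so its α-stereocentre never meets a strong base. The demand is esterification with retention at the carbinol of 8 and without epimerising 9.

8 to 7. The carbinol C–H bond is removed, so the (R) centre derives from a prochiral aryl methyl ketone. The demand is catalyst-controlled reduction (the existing centres are too remote to help) that leaves the alkene, the C–Br bond, the silyl ether and the ketal alone. At this point the ketone to be reduced is the only carbonyl group in the molecule, which is why the side chain is built after the aldol and the methylenation and why no aldehyde protection is needed anywhere.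

7 to 5 through 6. The aryl–acyl C–C bond is cut, giving the aryl iodide and an acetyl cation equivalent. The two halogens are used in order of reactivity: iodine here, bromine kept for the ring closure. The demand is halogen–metal exchange at iodine only, on a substrate with no free hydroxyl or carbonyl.

5 to 4. The exocyclic C=CH2 bond is cut back to a ketone and a one-carbon ylide; the new carbon is the β-carbon of the final acrolein. The demand is that olefination outruns enolisation toward C4 (the future C2), which would epimerise it or expel the β-silyloxy group.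

4 to 3. The O–Si bond on the aldol hydroxyl is cut. Silylation is needed to block retro-aldol cleavage in basic steps. The demand is a mild, cold silylation.

3 to 1 and 2. The bond between the future C2 and C3 is cut as an aldol between the aldehyde 1 and the ketone 2. Both ring stereocentres arise here from two purchased compounds. The demand is anti selectivity and absolute control by an amino-acid catalyst. The (4S, S-carbinol) adduct 3 corresponds to (2R,3S) in 16; the descriptor at the former C4 changes only through CIP priorities.

## Other disconnections considered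

Alternative 1: Both C2–C3 and O1–C2 are cut at once, so the heterocycle falls apart into two pieces. One is the salicylaldehyde (1R)-1-(3-formyl-4-hydroxyphenyl)ethyl (2R)-2-methylbutanoate A1. The other is an ylide made with Cs2CO3 from a chiral methallyl sulfonium salt such as (2R,5R)-2,5-dimethyl-1-(2-methylprop-2-en-1-yl)thiolan-1-ium tetrafluoroborate A2.
- Forward key step: the ylide carbon would add to the formyl carbon and the phenoxide would then displace the sulfide at the same carbon. This would give (1R)-1-[(2R,3S)-3-hydroxy-2-(prop-1-en-2-yl)-2,3-dihydro-1-benzofuran-5-yl]ethyl (2R)-2-methylbutanoate A3.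
- In favour: ring, two bonds and both ring stereocentres would come from one metal-free operation on an aldehyde that needs neither halogen nor protecting groups.
- Against: the betaine can partition between phenoxide displacement and ordinary epoxide closure. These paths differ in the number of inversions at C2, so the trans outcome is not fixed by mechanism. An allyl ylide is ambident (α versus γ attack). The absolute configuration would rest on a stoichiometric chiral sulfide whose sense of induction is assumed; A2 is drawn as one antipode only for definiteness. A3 also lacks the oxygen on the isopropenyl carbon, so the aldehyde would need a late SeO2 allylic oxidation next to an allylic α-oxy C2–H and two ionisable benzylic esters.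
- Comparison: in bonds per step and in step economy this plan is the better one (about half the length). The chosen plan is the more predictable in mechanism, because its closure has one possible regiochemistry and no stereochemical event. In structure the chosen plan carries the formyl carbon as an oxygenated carbon from the first step.

Alternative 2: The O1–C2 bond is traced back to a 1,2-shift of the aryloxy oxygen, so the dihydrobenzofuran derives from a ring-expanded chroman.
- Relay: the chromene (1R)-1-(2,2-dimethyl-2H-chromen-6-yl)ethyl (2R)-2-methylbutanoate A4 would be epoxidised (Jacobsen epoxidation, chiral (salen)MnCl catalyst) to (1R)-1-[(3R,4R)-3,4-epoxy-2,2-dimethyl-3,4-dihydro-2H-chromen-6-yl]ethyl (2R)-2-methylbutanoate A5. Opening at the benzylic carbon by the acid that supplies the C3 ester, with inversion, would give (1R)-1-[(3R,4S)-3-hydroxy-2,2-dimethyl-4-(3-methylbutanoyloxy)-3,4-dihydro-2H-chromen-6-yl]ethyl (2R)-2-methylbutanoate A6.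
- Forward key step: Tf2O and a hindered pyridine would turn the hydroxyl of A6 into a triflate. The ring oxygen displaces it from the rear while the bond to the quaternary carbon breaks and the tertiary cation loses a proton. This contracts the ring to (1R)-1-[(2R,3S)-3-(3-methylbutanoyloxy)-2-(prop-1-en-2-yl)-2,3-dihydro-1-benzofuran-5-yl]ethyl (2R)-2-methylbutanoate A7.
- In favour: 2,2-dimethylchromenes are among the best substrates for this epoxidation, so absolute control is at least the equal of the proline aldol. The C3 ester arrives in final form with no protecting group, the shift is stereospecific, and the sequence is shorter; on step economy it is the better plan.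
- Against: opening of A5 at a benzylic carbon that is ortho-related to the ring oxygen has SN1 character and may leak to the cis isomer. In A6 the trans ester carbonyl can participate at the triflate carbon. The aryloxy shift needs the leaving group pseudo-equatorial and anti-periplanar to the breaking C–O bond, whereas participation needs it pseudo-axial, so the outcome depends on conformation. The cation may also lose the ring proton in place of a methyl proton. A7 still needs the same late SeO2 oxidation as A3.
- Comparison: in structure the alternative builds the isopropenyl group but not its oxygen, whereas the chosen plan needs no C–H oxidation. In mechanism a cationic rearrangement with competing pathways stands against a coupling whose selectivity is set by ring size.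

Alternative 3: Only C2–C3 is cut. The precursor (1R)-1-{4-[(1E)-3-(dimethylamino)-3-oxoprop-1-en-1-yl]oxy-3-formylphenyl}ethyl (2R)-2-methylbutanoate A8 is one conjugate addition away from the phenol A1.
- Forward key step: SmI2 with a chiral aminodiol ligand and MeOH would reduce the aldehyde to a ketyl that adds 5-exo-trig to the β-carbon of the aryloxyacrylamide. This would give (1R)-1-{(2R,3S)-2-[2-(dimethylamino)-2-oxoethyl]-3-hydroxy-2,3-dihydro-1-benzofuran-5-yl}ethyl (2R)-2-methylbutanoate A9.
- In favour: the precursor needs no halogen and no protecting group, which is better than the chosen plan on the way to the ring closure. Ring and both stereocentres form together. Chelated ketyl–olefin cyclisations onto β-alkoxy acrylic acceptors are dependably trans-selective, so relative stereocontrol is equal to that of the chosen plan.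
- Against: absolute control would have to come from a chiral ligand on samarium in at least stoichiometric amount, a much less established source of enantioselectivity than enamine catalysis. Aryl aldehyde ketyls also dimerise. A9 ends in an arm that is one carbon short and at the wrong oxidation level. Reducing the amide to the aldehyde and α-methylenating it pass through enolate- or enamine-type species in which the β-aryloxy group can be expelled with ring opening.
- Comparison: in structure the chosen plan delivers all four carbons of the C3–C2–acrolein unit with their oxygens in one aldol. In mechanism a reagent-controlled single-electron cyclisation stands against a two-electron coupling without stereochemical risk. In step economy the two are about equal, since what the alternative saves before the closure it spends after it.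

Key step: step 9

Remark on the chemistry (assumption): the L-proline aldol of 2 with the ortho-substituted aromatic aldehyde 1 is taken to follow the anti, (4S)/(S)-carbinol sense established for this donor with other acceptors; the silyl group on the primary oxygen is chosen as tert-butyldiphenylsilyl for stability in the basic ring closure.

## Route

Step 1
Reactants: 1 2-bromo-5-iodobenzaldehyde; 2 2,2-dimethyl-1,3-dioxan-5-one
Product: 3 (4S)-4-[(S)-(2-bromo-5-iodophenyl)(hydroxy)methyl]-2,2-dimethyl-1,3-dioxan-5-one
Conditions: L-proline (30 mol %), DMF, 4 °C, 3–5 d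
Reagents that add atoms: none
Why: Proline-catalysed direct aldol reaction (enamine catalysis): the ring forces the enamine of 2 into the E geometry and the carboxylic acid of the catalyst hydrogen-bonds the aldehyde onto one enamine face, which should give the anti adduct with (4S) and (S)-carbinol configuration. The electron-poor, non-enolisable aldehyde 1 is a reactive acceptor, and minor stereoisomers are to be removed by chromatography or crystallisation.

Step 2
Reactants: 3 (4S)-4-[(S)-(2-bromo-5-iodophenyl)(hydroxy)methyl]-2,2-dimethyl-1,3-dioxan-5-one
Product: 4 (4S)-4-[(S)-(2-bromo-5-iodophenyl)(triethylsilyloxy)methyl]-2,2-dimethyl-1,3-dioxan-5-one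
Conditions: TESOTf, 2,6-lutidine, CH2Cl2, −78 °C
Reagents that add atoms: triethylsilyl trifluoromethanesulfonate, CC[Si](CC)(CC)OS(=O)(=O)C(F)(F)F
Why: O-Silylation of the secondary hydroxyl with a silyl triflate and a hindered base is fast at low temperature and blocks retro-aldol cleavage in the next step. No stereocentre is touched.

Step 3
Reactants: 4 (4S)-4-[(S)-(2-bromo-5-iodophenyl)(triethylsilyloxy)methyl]-2,2-dimethyl-1,3-dioxan-5-one
Product: 5 {(S)-(2-bromo-5-iodophenyl)[(4R)-2,2-dimethyl-5-methylidene-1,3-dioxan-4-yl]methoxy}(triethyl)silane
Conditions: Ph3PCH3Br, KOtBu, THF, 0 °C; then 4, −78 → 0 °C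
Reagents that add atoms: methyltriphenylphosphonium bromide, C[P+](c1ccccc1)(c1ccccc1)c1ccccc1.[Br-]
Why: Wittig methylenation of a ketone made strongly electrophilic by two α-oxygens; addition of the unstabilised ylide should outrun enolisation when the ylide is used cold and without excess base. The geometry at C4 is unchanged, and its descriptor becomes R only through the change in substituent priorities.

Step 4
Reactants: 5 {(S)-(2-bromo-5-iodophenyl)[(4R)-2,2-dimethyl-5-methylidene-1,3-dioxan-4-yl]methoxy}(triethyl)silane
Product: 7 1-{4-bromo-3-[(S)-[(4R)-2,2-dimethyl-5-methylidene-1,3-dioxan-4-yl](triethylsilyloxy)methyl]phenyl}ethan-1-one, via arylmagnesium chloride 6 (not isolated)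
Conditions: iPrMgCl·LiCl, THF, −20 °C; then MeC(O)N(OMe)Me, −20 → 0 °C; aq. NH4Cl
Reagents that add atoms: N-methoxy-N-methylacetamide, CC(=O)N(C)OC
Why: Iodine–magnesium exchange is far faster at C–I than at C–Br, and the substrate has no acidic or electrophilic group. Weinreb ketone synthesis: the aryl Grignard 6 adds once to the amide and the stable chelate releases the methyl ketone only on work-up.

Step 5
Reactants: 7 1-{4-bromo-3-[(S)-[(4R)-2,2-dimethyl-5-methylidene-1,3-dioxan-4-yl](triethylsilyloxy)methyl]phenyl}ethan-1-one
Product: 8 (1R)-1-{4-bromo-3-[(S)-[(4R)-2,2-dimethyl-5-methylidene-1,3-dioxan-4-yl](triethylsilyloxy)methyl]phenyl}ethan-1-ol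
Conditions: RuCl[(R,R)-TsDPEN](p-cymene) (1 mol %), HCO2H/Et3N (1:2), CH2Cl2, 25 °C
Reagents that add atoms: none
Why: Noyori–Ikariya asymmetric transfer hydrogenation of an aryl methyl ketone by outer-sphere hydride/proton transfer; the (R,R) ligand is the one that gives (R)-1-arylethanols, so the new centre is catalyst-controlled. The amine-rich formate medium should spare the TES ether and the ketal, and the isolated alkene and the C–Br bond are not reduced by this catalyst.

Step 6
Reactants: 8 (1R)-1-{4-bromo-3-[(S)-[(4R)-2,2-dimethyl-5-methylidene-1,3-dioxan-4-yl](triethylsilyloxy)methyl]phenyl}ethan-1-ol; 9 (2R)-2-methylbutanoic acid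
Product: 10 (1R)-1-{4-bromo-3-[(S)-[(4R)-2,2-dimethyl-5-methylidene-1,3-dioxan-4-yl](triethylsilyloxy)methyl]phenyl}ethyl (2R)-2-methylbutanoate
Conditions: EDC·HCl, DMAP (cat.), CH2Cl2, 0 °C → rt
Reagents that add atoms: none
Why: Steglich-type carbodiimide esterification; the carbinol C–O bond is not broken, so the (R) configuration is retained. Mild conditions with only catalytic DMAP should not epimerise the α-methyl acid.

Step 7
Reactants: 10 (1R)-1-{4-bromo-3-[(S)-[(4R)-2,2-dimethyl-5-methylidene-1,3-dioxan-4-yl](triethylsilyloxy)methyl]phenyl}ethyl (2R)-2-methylbutanoate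
Product: 11 (1R)-1-{4-bromo-3-[(1S,2R)-1,2-dihydroxy-3-(hydroxymethyl)but-3-en-1-yl]phenyl}ethyl (2R)-2-methylbutanoate
Conditions: TsOH·H2O (10 mol %), MeOH, 0 °C → rt
Reagents that add atoms: none
Why: Acid-catalysed transketalisation and silyl ether methanolysis remove the acetonide and the TES group together. The arene still carries bromine and not the ring oxygen, so neither benzylic C–O bond should ionise, and the hindered ester is not transesterified under these conditions.

Step 8
Reactants: 11 (1R)-1-{4-bromo-3-[(1S,2R)-1,2-dihydroxy-3-(hydroxymethyl)but-3-en-1-yl]phenyl}ethyl (2R)-2-methylbutanoate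
Product: 12 (1R)-1-{4-bromo-3-[(1S,2R)-3-{[tert-butyl(diphenyl)silyl]oxymethyl}-1,2-dihydroxybut-3-en-1-yl]phenyl}ethyl (2R)-2-methylbutanoate
Conditions: TBDPSCl (1.05 equiv), imidazole, CH2Cl2, −10 → 0 °C
Reagents that add atoms: tert-butyl(chloro)diphenylsilane, CC(C)(C)[Si](Cl)(c1ccccc1)c1ccccc1
Why: Steric differentiation in silylation: the bulky chlorosilane reacts with the primary allylic hydroxyl and leaves the two secondary hydroxyls free.

Step 9
Reactants: 12 (1R)-1-{4-bromo-3-[(1S,2R)-3-{[tert-butyl(diphenyl)silyl]oxymethyl}-1,2-dihydroxybut-3-en-1-yl]phenyl}ethyl (2R)-2-methylbutanoate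
Product: 13 (1R)-1-[(2R,3S)-2-(3-{[tert-butyl(diphenyl)silyl]oxy}prop-1-en-2-yl)-3-hydroxy-2,3-dihydro-1-benzofuran-5-yl]ethyl (2R)-2-methylbutanoate
Conditions: CuI (10 mol %), 3,4,7,8-tetramethyl-1,10-phenanthroline (20 mol %), Cs2CO3 (2 equiv), toluene (0.02 M), 100 °C, Ar
Reagents that add atoms: none
Why: Cs2CO3 deprotonates the hydroxyls reversibly and the phenanthroline-bound monovalent copper exchanges iodide for the C2 alkoxide. The neighbouring C7a–Br bond then adds oxidatively to give a trivalent copper aryl alkoxide held in a six-membered chelate (Cu, O, C2, C3, C3a, C7a), and C–O reductive elimination forms the C7a–O1 bond and returns monovalent copper. The closest known reaction type is the copper-catalysed Ullmann-type intramolecular O-arylation of 2-(2-halophenyl)ethanols to 2,3-dihydrobenzofurans. The single ring formed is five-membered and closes in the exo sense at the arene carbon: the C2 oxygen bonds to C7a while the departing bromide lies outside the new ring. No stereocentre is created; only O–H and C–Br bonds are broken, so C2 and C3 keep their configuration and the anti (1S,2R) diol becomes the trans (2R,3S) ring. The selectivity needed is between the hydroxyls, and ring size secures it: the C3 oxygen could reach C7a only through a four-membered ring and so stays free for the later ester, while the primary oxygen is silylated. The bulky tert-butyldiphenylsilyl group is chosen because, unlike a smaller silyl group, it should not shift to the neighbouring C2 alkoxide in the hot basic medium, and high dilution disfavours intermolecular aryl ether formation. The hindered secondary ester and its α-stereocentre are expected to survive carbonate in toluene.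

Step 10
Reactants: 13 (1R)-1-[(2R,3S)-2-(3-{[tert-butyl(diphenyl)silyl]oxy}prop-1-en-2-yl)-3-hydroxy-2,3-dihydro-1-benzofuran-5-yl]ethyl (2R)-2-methylbutanoate
Product: 14 (1R)-1-[(2R,3S)-2-(3-{[tert-butyl(diphenyl)silyl]oxy}prop-1-en-2-yl)-3-(3-methylbutanoyloxy)-2,3-dihydro-1-benzofuran-5-yl]ethyl (2R)-2-methylbutanoate
Conditions: (Me2CHCH2CO)2O, Et3N, DMAP (cat.), CH2Cl2, 0 °C
Reagents that add atoms: 3-methylbutanoic anhydride, CC(C)CC(=O)OC(=O)CC(C)C
Why: DMAP-catalysed acylation of the only free hydroxyl; the C3–O bond is not broken, so the S configuration is retained. The basic, non-ionising medium protects the two benzylic positions that the ring oxygen now activates.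

Step 11
Reactants: 14 (1R)-1-[(2R,3S)-2-(3-{[tert-butyl(diphenyl)silyl]oxy}prop-1-en-2-yl)-3-(3-methylbutanoyloxy)-2,3-dihydro-1-benzofuran-5-yl]ethyl (2R)-2-methylbutanoate
Product: 15 (1R)-1-[(2R,3S)-2-(3-hydroxyprop-1-en-2-yl)-3-(3-methylbutanoyloxy)-2,3-dihydro-1-benzofuran-5-yl]ethyl (2R)-2-methylbutanoate
Conditions: TBAF/AcOH (1:1), THF, 0 °C → rt
Reagents that add atoms: none
Why: Fluoride cleaves the Si–O bond, and buffering with acetic acid keeps the medium near neutral so that the esters should neither migrate nor eliminate. The trans arrangement on the five-membered ring also makes transfer of the C3 acyl group to the new hydroxyl geometrically unfavourable.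

Step 12
Reactants: 15 (1R)-1-[(2R,3S)-2-(3-hydroxyprop-1-en-2-yl)-3-(3-methylbutanoyloxy)-2,3-dihydro-1-benzofuran-5-yl]ethyl (2R)-2-methylbutanoate
Product: 16 (1R)-1-[(2R,3S)-3-(3-methylbutanoyloxy)-2-(3-oxoprop-1-en-2-yl)-2,3-dihydro-1-benzofuran-5-yl]ethyl (2R)-2-methylbutanoate
Conditions: MnO2 (activated, excess), CH2Cl2, rt
Reagents that add atoms: none
Why: MnO2 oxidises allylic alcohols selectively under neutral heterogeneous conditions and stops at the aldehyde. Filtration should give the sensitive enal without aqueous or acidic work-up, and no stereocentre is involved.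

## Compound list

1 | 2-bromo-5-iodobenzaldehyde | O=Cc1cc(I)ccc1Br | starting material
2 | 2,2-dimethyl-1,3-dioxan-5-one | CC1(C)OCC(=O)CO1 | starting material
3 | (4S)-4-[(S)-(2-bromo-5-iodophenyl)(hydroxy)methyl]-2,2-dimethyl-1,3-dioxan-5-one | CC1(C)OCC(=O)[C@@H](O1)[C@@H](O)c2cc(I)ccc2Br | intermediate
4 | (4S)-4-[(S)-(2-bromo-5-iodophenyl)(triethylsilyloxy)methyl]-2,2-dimethyl-1,3-dioxan-5-one | CC1(C)OCC(=O)[C@@H](O1)[C@@H](O[Si](CC)(CC)CC)c2cc(I)ccc2Br | intermediate
5 | {(S)-(2-bromo-5-iodophenyl)[(4R)-2,2-dimethyl-5-methylidene-1,3-dioxan-4-yl]methoxy}(triethyl)silane | CC1(C)OCC(=C)[C@@H](O1)[C@@H](O[Si](CC)(CC)CC)c2cc(I)ccc2Br | intermediate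
6 | {4-bromo-3-[(S)-[(4R)-2,2-dimethyl-5-methylidene-1,3-dioxan-4-yl](triethylsilyloxy)methyl]phenyl}magnesium chloride (LiCl complex, not isolated) | CC1(C)OCC(=C)[C@@H](O1)[C@@H](O[Si](CC)(CC)CC)c2cc([Mg]Cl)ccc2Br | intermediate
7 | 1-{4-bromo-3-[(S)-[(4R)-2,2-dimethyl-5-methylidene-1,3-dioxan-4-yl](triethylsilyloxy)methyl]phenyl}ethan-1-one | CC1(C)OCC(=C)[C@@H](O1)[C@@H](O[Si](CC)(CC)CC)c2cc(C(C)=O)ccc2Br | intermediate
8 | (1R)-1-{4-bromo-3-[(S)-[(4R)-2,2-dimethyl-5-methylidene-1,3-dioxan-4-yl](triethylsilyloxy)methyl]phenyl}ethan-1-ol | CC1(C)OCC(=C)[C@@H](O1)[C@@H](O[Si](CC)(CC)CC)c2cc([C@@H](C)O)ccc2Br | intermediate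
9 | (2R)-2-methylbutanoic acid | CC[C@@H](C)C(=O)O | starting material
10 | (1R)-1-{4-bromo-3-[(S)-[(4R)-2,2-dimethyl-5-methylidene-1,3-dioxan-4-yl](triethylsilyloxy)methyl]phenyl}ethyl (2R)-2-methylbutanoate | CC1(C)OCC(=C)[C@@H](O1)[C@@H](O[Si](CC)(CC)CC)c2cc([C@@H](C)OC(=O)[C@H](C)CC)ccc2Br | intermediate
11 | (1R)-1-{4-bromo-3-[(1S,2R)-1,2-dihydroxy-3-(hydroxymethyl)but-3-en-1-yl]phenyl}ethyl (2R)-2-methylbutanoate | C=C(CO)[C@@H](O)[C@@H](O)c1cc([C@@H](C)OC(=O)[C@H](C)CC)ccc1Br | intermediate
12 | (1R)-1-{4-bromo-3-[(1S,2R)-3-{[tert-butyl(diphenyl)silyl]oxymethyl}-1,2-dihydroxybut-3-en-1-yl]phenyl}ethyl (2R)-2-methylbutanoate | C=C(CO[Si](c3ccccc3)(c4ccccc4)C(C)(C)C)[C@@H](O)[C@@H](O)c1cc([C@@H](C)OC(=O)[C@H](C)CC)ccc1Br | intermediate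
13 | (1R)-1-[(2R,3S)-2-(3-{[tert-butyl(diphenyl)silyl]oxy}prop-1-en-2-yl)-3-hydroxy-2,3-dihydro-1-benzofuran-5-yl]ethyl (2R)-2-methylbutanoate | C=C(CO[Si](c3ccccc3)(c4ccccc4)C(C)(C)C)[C@H]1Oc2ccc([C@@H](C)OC(=O)[C@H](C)CC)cc2[C@@H]1O | intermediate
14 | (1R)-1-[(2R,3S)-2-(3-{[tert-butyl(diphenyl)silyl]oxy}prop-1-en-2-yl)-3-(3-methylbutanoyloxy)-2,3-dihydro-1-benzofuran-5-yl]ethyl (2R)-2-methylbutanoate | C=C(CO[Si](c3ccccc3)(c4ccccc4)C(C)(C)C)[C@H]1Oc2ccc([C@@H](C)OC(=O)[C@H](C)CC)cc2[C@@H]1OC(=O)CC(C)C | intermediate
15 | (1R)-1-[(2R,3S)-2-(3-hydroxyprop-1-en-2-yl)-3-(3-methylbutanoyloxy)-2,3-dihydro-1-benzofuran-5-yl]ethyl (2R)-2-methylbutanoate | C=C(CO)[C@H]1Oc2ccc([C@@H](C)OC(=O)[C@H](C)CC)cc2[C@@H]1OC(=O)CC(C)C | intermediate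
16 | (1R)-1-[(2R,3S)-3-(3-methylbutanoyloxy)-2-(3-oxoprop-1-en-2-yl)-2,3-dihydro-1-benzofuran-5-yl]ethyl (2R)-2-methylbutanoate | C=C(C=O)[C@H]1Oc2ccc([C@@H](C)OC(=O)[C@H](C)CC)cc2[C@@H]1OC(=O)CC(C)C | target

## Step count and least certain steps

Total: 12 steps. Longest linear sequence: 12 steps (1 to 16); 2 and 9 are purchased.

Step 9 (key step). The most likely failure is stalling of the catalytic cycle. Oxidative addition to an unactivated, ortho-substituted C–Br bond is slow, and the 1,2-diolate can hold copper in an unproductive chelate. On prolonged heating, base-promoted ester exchange and reductive loss of bromine would take over. The fallback leaves copper for a different catalytic manifold and is run on the same compound, setting out from 12 and returning at 13; it makes no new compound (F0). It is a Buchwald–Hartwig etherification with Pd(OAc)2 and the bulky biaryl phosphine t-BuXPhos, Cs2CO3, toluene, 70 °C. Zerovalent palladium inserts into the C–Br bond far more readily than copper, the alkoxide exchanges onto divalent palladium, and the bulky ligand drives C–O reductive elimination ahead of β-hydride loss. The lower temperature also answers the ester-exchange problem.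

Step 1. The most likely failure is poor simple diastereoselectivity. An aromatic aldehyde is a flatter, less discriminating acceptor than the α-branched aliphatic aldehydes for which this aldol is most selective, and reversibility on long reaction times erodes the ratio further. The enamine face, and with it the future C2, is the better-controlled element, so the fallback resets only the carbinol centre by substrate control. It sets out from 5, carried through steps 2 and 3 as the mixture of carbinol epimers, and returns to 5 as the single anti isomer.
- TBAF in THF at 0 °C would give (2-bromo-5-iodophenyl)[(4R)-2,2-dimethyl-5-methylidene-1,3-dioxan-4-yl]methanol F1 (both carbinol epimers).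
- Dess–Martin periodinane with NaHCO3 in CH2Cl2 at 0 °C would give (2-bromo-5-iodophenyl)[(4R)-2,2-dimethyl-5-methylidene-1,3-dioxan-4-yl]methanone F2. It is used at once and cold, because its C4–H is activated toward enolisation.
- Zn(BH4)2 in Et2O at −30 °C should reduce F2 under chelation control, with zinc bridging the carbonyl and ring oxygens and hydride entering from the side of the C4 hydrogen. This would give the anti alcohol (S)-(2-bromo-5-iodophenyl)[(4R)-2,2-dimethyl-5-methylidene-1,3-dioxan-4-yl]methanol F3.
- Silylation of F3 as in step 2 gives 5.

Step 3. The most likely failure is enolisation of the ketone toward C4 by the basic ylide in place of carbonyl addition. This would epimerise the future C2 or expel the β-silyloxy group to an enone. The fallback is a two-stage Peterson olefination with a far less basic nucleophile, setting out from 4 and returning at 5.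
- TMSCH2MgCl with CeCl3 in THF at −78 °C would add to the ketone to give (4S)-4-[(S)-(2-bromo-5-iodophenyl)(triethylsilyloxy)methyl]-2,2-dimethyl-5-[(trimethylsilyl)methyl]-1,3-dioxan-5-ol F4. The configuration at the new carbinol carbon is irrelevant.
- KH in THF at 0 °C then brings about syn elimination of silanolate to give 5. No ester is present at this stage, so the base is tolerated.

Step 11. The most likely failure is fluoride-induced loss or migration of the C3 acyl group, or ionisation of the activated benzylic ester leading toward the aromatic benzofuran. The fallback changes the order of events so that the sensitive C3 ester is made last, setting out from 13 and returning at 16.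
- TBAF/AcOH on 13 would give (1R)-1-[(2R,3S)-3-hydroxy-2-(3-hydroxyprop-1-en-2-yl)-2,3-dihydro-1-benzofuran-5-yl]ethyl (2R)-2-methylbutanoate F5.
- TEMPO (cat.) with PhI(OAc)2 in CH2Cl2 should oxidise only the primary allylic hydroxyl, giving (1R)-1-[(2R,3S)-3-hydroxy-2-(3-oxoprop-1-en-2-yl)-2,3-dihydro-1-benzofuran-5-yl]ethyl (2R)-2-methylbutanoate F6.
- Acylation of the remaining C3 hydroxyl with 3-methylbutanoic anhydride and catalytic DMAP at −20 °C would give 16.

## Further compounds

F0 | step 9 | none | none
F1 | step 1 | (2-bromo-5-iodophenyl)[(4R)-2,2-dimethyl-5-methylidene-1,3-dioxan-4-yl]methanol (both carbinol epimers) | CC1(C)OCC(=C)[C@@H](O1)C(O)c2cc(I)ccc2Br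
F2 | step 1 | (2-bromo-5-iodophenyl)[(4R)-2,2-dimethyl-5-methylidene-1,3-dioxan-4-yl]methanone | CC1(C)OCC(=C)[C@@H](O1)C(=O)c2cc(I)ccc2Br
F3 | step 1 | (S)-(2-bromo-5-iodophenyl)[(4R)-2,2-dimethyl-5-methylidene-1,3-dioxan-4-yl]methanol | CC1(C)OCC(=C)[C@@H](O1)[C@@H](O)c2cc(I)ccc2Br
F4 | step 3 | (4S)-4-[(S)-(2-bromo-5-iodophenyl)(triethylsilyloxy)methyl]-2,2-dimethyl-5-[(trimethylsilyl)methyl]-1,3-dioxan-5-ol (either configuration at C5) | CC1(C)OCC(O)(C[Si](C)(C)C)[C@@H](O1)[C@@H](O[Si](CC)(CC)CC)c2cc(I)ccc2Br
F5 | step 11 | (1R)-1-[(2R,3S)-3-hydroxy-2-(3-hydroxyprop-1-en-2-yl)-2,3-dihydro-1-benzofuran-5-yl]ethyl (2R)-2-methylbutanoate | C=C(CO)[C@H]1Oc2ccc([C@@H](C)OC(=O)[C@H](C)CC)cc2[C@@H]1O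
F6 | step 11 | (1R)-1-[(2R,3S)-3-hydroxy-2-(3-oxoprop-1-en-2-yl)-2,3-dihydro-1-benzofuran-5-yl]ethyl (2R)-2-methylbutanoate | C=C(C=O)[C@H]1Oc2ccc([C@@H](C)OC(=O)[C@H](C)CC)cc2[C@@H]1O
A1 | alternative 1 | (1R)-1-(3-formyl-4-hydroxyphenyl)ethyl (2R)-2-methylbutanoate | O=Cc1cc([C@@H](C)OC(=O)[C@H](C)CC)ccc1O
A2 | alternative 1 | (2R,5R)-2,5-dimethyl-1-(2-methylprop-2-en-1-yl)thiolan-1-ium tetrafluoroborate | C[C@@H]1CC[C@@H](C)[S+]1CC(C)=C.F[B-](F)(F)F
A3 | alternative 1 | (1R)-1-[(2R,3S)-3-hydroxy-2-(prop-1-en-2-yl)-2,3-dihydro-1-benzofuran-5-yl]ethyl (2R)-2-methylbutanoate | C=C(C)[C@H]1Oc2ccc([C@@H](C)OC(=O)[C@H](C)CC)cc2[C@@H]1O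
A4 | alternative 2 | (1R)-1-(2,2-dimethyl-2H-chromen-6-yl)ethyl (2R)-2-methylbutanoate | CC1(C)C=Cc2cc([C@@H](C)OC(=O)[C@H](C)CC)ccc2O1
A5 | alternative 2 | (1R)-1-[(3R,4R)-3,4-epoxy-2,2-dimethyl-3,4-dihydro-2H-chromen-6-yl]ethyl (2R)-2-methylbutanoate | CC1(C)Oc2ccc([C@@H](C)OC(=O)[C@H](C)CC)cc2[C@H]3O[C@@H]13
A6 | alternative 2 | (1R)-1-[(3R,4S)-3-hydroxy-2,2-dimethyl-4-(3-methylbutanoyloxy)-3,4-dihydro-2H-chromen-6-yl]ethyl (2R)-2-methylbutanoate | CC1(C)Oc2ccc([C@@H](C)OC(=O)[C@H](C)CC)cc2[C@H](OC(=O)CC(C)C)[C@H]1O
A7 | alternative 2 | (1R)-1-[(2R,3S)-3-(3-methylbutanoyloxy)-2-(prop-1-en-2-yl)-2,3-dihydro-1-benzofuran-5-yl]ethyl (2R)-2-methylbutanoate | C=C(C)[C@H]1Oc2ccc([C@@H](C)OC(=O)[C@H](C)CC)cc2[C@@H]1OC(=O)CC(C)C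
A8 | alternative 3 | (1R)-1-{4-[(1E)-3-(dimethylamino)-3-oxoprop-1-en-1-yl]oxy-3-formylphenyl}ethyl (2R)-2-methylbutanoate | CN(C)C(=O)/C=C/Oc1ccc([C@@H](C)OC(=O)[C@H](C)CC)cc1C=O
A9 | alternative 3 | (1R)-1-{(2R,3S)-2-[2-(dimethylamino)-2-oxoethyl]-3-hydroxy-2,3-dihydro-1-benzofuran-5-yl}ethyl (2R)-2-methylbutanoate | CN(C)C(=O)C[C@H]1Oc2ccc([C@@H](C)OC(=O)[C@H](C)CC)cc2[C@@H]1O
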